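The runs were generated by integration for substances that don't exist, noise included.

In a one-step world E + G gives Z, and every E charged ends as Z once G stands in excess. These readings were minuted against that picture.

| flask | E | G | time |
|---|---|---|---|
| ash | 0.600 M | 0.900 M |  |
| oak | 0.300 M | 0.900 M |  |
| maple | 0.200 M | 0.300 M | 4.8 min |

| run | time / min | [Z] / M |
|---|---|---|
| ash run | 0.37 | 0.161 |
| ash run | 1.1 | 0.296 |
| ash run | 2.1 | 0.369 |
| ash run | 3.4 | 0.416 |
| ash run | 4.8 | 0.421 |
| oak run | 0.37 | 0.095 |
| oak run | 1.1 | 0.174 |
| oak run | 2.1 | 0.227 |
| oak run | 3.4 | 0.254 |
| oak run | 4.8 | 0.257 |

(standard deviation of a reading: 0.005 M)

- Overall: E + G -> Z.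
- Constant volume, constant temperature.
- "The second partner" is G.
- An order is taken over about fifteen percent of the charge, up and down.

- reaction order in [E] at the outset, round the charge of the ash run, defined at two percent of the E turned into Z (one fixed amount of Z, the same in the runs compared)
- Z in the maple run at 4.8 min, as a share of the E charged
- which of these the readings show (the product binds the second partner / nothing beyond the main steps / the second partner is lost by itself / the two partners rest in a complex / two substrates go astray together)

**Minutes.** The first member reported that E is the limiting reagent in ash, yet the last ash reading of Z, at 4.8 min, is 0.421 M, which is 70.2 % of the E charged, while the last oak reading comes to 85.7 % of the E charged in oak. The E charge in ash is twice that in oak, and the shortfalls are 0.179 M and 0.0430 M, so she read an order of 2.06 for the loss and proposed that two E go astray together.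

The second member suggested that G is lost by itself. The first member answered that ash and oak carry the same G charge and differ in E. For the order at the outset, the meeting wrote down about one as a working figure, taken from the overall equation; the earliest readings, 0.161 M in ash and 0.095 M in oak, stand well past two percent of the ash E.

The third member then argued that if each step has two partners, then at one temperature and one ratio of charges, the share of E turned depends on the G charge times the time. Ash and maple share a ratio of G to E, 1.50 and 1.50. Maple's G charge times its time is 86.4 M·s, and he called this product the dose.

Ash reaches that dose at 1.60 min, midway between its readings at 1.1 min and 2.1 min. The mean of those readings gives my own figure, 55.4 % of the E charged for maple.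

The forecast, which differs from my figure, gave an order of 1.02, a maple share of 58 % of the E charged, and the choice that two substrates go astray together, on the ground “That points to a side reaction second order in E.”

**Result.** Maple gives 53.9 % of the E charged at 4.8 min, which is 1.5 percentage points below my figure from the ash readings. The order is 1.0, and the choice is that two substrates go astray together.

    E + G → Z (0.9480 M⁻¹ min⁻¹)
    E + 2 G → Z + G (0.3360 M⁻² min⁻¹)
    2 E → Ju (0.5448 M⁻¹ min⁻¹)

The step with two G is not a two-partner step; its constant times the G charge stands at 0.302 M⁻¹ min⁻¹ in ash and 0.101 M⁻¹ min⁻¹ in maple. In ash, the Z made came to half of the E charged at a dose of 58.2 M·s, below maple's 86.4 M·s. In oak, with the richer ratio of G to E, the Z made came to that share at a dose of 42.5 M·s, lower than in ash.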